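The target is disconnected at the C4–C8 interflavan bond into a (2S)-flavan-4-yl cation and per-benzylated (−)-epigallocatechin, whose ring C is closed by forming the aryl ether bond O1–C8a. The key step is a one-pot double nucleophilic aromatic substitution: the C2 alkoxide of an open-chain syn diol monoether attacks a 4-benzyloxy-2,6-difluorophenyl ring to close ring C, and benzyl oxide then replaces the second fluorine at C5. It exploits that C8a and C5, the two positions of ring A ortho to C4a, both carry oxygen, so the fluorines are equivalent, and that bonding at O1 and sp2 C8a leaves C2 and C3 untouched, giving the 2,3-cis series directly.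

Key step: step 7

Step 1
Reactants: 1 4-bromo-3,5-difluorophenol
Product: 2 5-(benzyloxy)-2-bromo-1,3-difluorobenzene
Conditions: BnBr, K2CO3, DMF, rt
Reagents that add atoms: benzyl bromide, BrCc1ccccc1
Why: Williamson ether synthesis on the only acidic site should give the benzyl ether cleanly.

Step 2
Reactants: 2 5-(benzyloxy)-2-bromo-1,3-difluorobenzene; 3 methyl (2R)-oxirane-2-carboxylate
Product: 5 methyl (2R)-3-[4-(benzyloxy)-2,6-difluorophenyl]-2-hydroxypropanoate, via arylmagnesium chloride 4 (not isolated)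
Conditions: i-PrMgCl·LiCl, THF, −20 °C; then CuI (10 mol %), 3, −40 to 0 °C; aqueous work-up
Reagents that add atoms: none
Why: Bromine–magnesium exchange is fast on a bromide flanked by two fluorines, and copper-catalysed SN2 opening of the glycidic ester should occur at the unsubstituted C3, so the (R) centre of 3 is carried over untouched as the future C3.

Step 3
Reactants: 5 methyl (2R)-3-[4-(benzyloxy)-2,6-difluorophenyl]-2-hydroxypropanoate
Product: 6 methyl (2R)-2-(benzyloxy)-3-[4-(benzyloxy)-2,6-difluorophenyl]propanoate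
Conditions: BnOC(=NH)CCl3, TfOH (cat.), CH2Cl2/cyclohexane, rt
Reagents that add atoms: benzyl 2,2,2-trichloroacetimidate, ClC(Cl)(Cl)C(=N)OCc1ccccc1
Why: Acid-catalysed O-benzylation with the trichloroacetimidate avoids base, so the α-oxygenated ester centre should not epimerise.

Step 4
Reactants: 6 methyl (2R)-2-(benzyloxy)-3-[4-(benzyloxy)-2,6-difluorophenyl]propanoate
Product: 7 (2R)-2-(benzyloxy)-3-[4-(benzyloxy)-2,6-difluorophenyl]propanal
Conditions: i-Bu2AlH (1.1 equiv), CH2Cl2, −78 °C; Rochelle salt work-up; used crude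
Reagents that add atoms: none
Why: Half-reduction of an α-alkoxy ester should stop at the chelated aluminium hemiacetal at −78 °C and release the aldehyde on work-up.

Step 5
Reactants: 8 5-bromobenzene-1,2,3-triol
Product: 9 5-bromo-1,2,3-tris(benzyloxy)benzene
Conditions: BnBr, K2CO3, DMF, 60 °C
Reagents that add atoms: benzyl bromide, BrCc1ccccc1
Why: Threefold Williamson ether synthesis should protect all phenols of the ring B building block.

Step 6
Reactants: 7 (2R)-2-(benzyloxy)-3-[4-(benzyloxy)-2,6-difluorophenyl]propanal; 9 5-bromo-1,2,3-tris(benzyloxy)benzene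
Product: 11 (1R,2R)-2-(benzyloxy)-3-[4-(benzyloxy)-2,6-difluorophenyl]-1-[3,4,5-tris(benzyloxy)phenyl]propan-1-ol, via arylmagnesium bromide 10 (not isolated)
Conditions: 9, Mg, THF, rt; then 7 precomplexed with MgBr2·OEt2, CH2Cl2, −78 °C
Reagents that add atoms: none
Why: Grignard addition under Cram chelate control (magnesium bridging the carbonyl and α-benzyloxy oxygens) should deliver the aryl group to the face of the α-hydrogen, which sets (1R), syn to the (2R) benzyloxy centre.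

Step 7
Reactants: 11 (1R,2R)-2-(benzyloxy)-3-[4-(benzyloxy)-2,6-difluorophenyl]-1-[3,4,5-tris(benzyloxy)phenyl]propan-1-ol
Product: 13 (2R,3R)-3,5,7-tris(benzyloxy)-2-[3,4,5-tris(benzyloxy)phenyl]chromane, via 5-fluoroflavan 12 (not isolated)
Conditions: KH (1.2 equiv), NMP, 0 °C to rt; then BnOK (from BnOH and KH, 3 equiv), 100 °C
Reagents that add atoms: benzyl alcohol, OCc1ccccc1
Why: KH turns the free hydroxyl at the future C2 of 11 into its potassium alkoxide, which adds to one of the two equivalent C–F carbons ortho to the benzylic CH2 and expels fluoride through a Meisenheimer-type adduct (O1–C8a formed, 12); benzyl oxide then displaces the remaining C5 fluoride of 12 in a second, intermolecular substitution to give 13. The closest known reaction type is nucleophilic aromatic substitution of non-activated fluoroarenes by potassium alkoxides in dipolar aprotic solvents, as used for aryl alkyl ethers and chromans. Ring C is closed in the 6-exo-trig mode, the alkoxide oxygen attacking the aromatic carbon. No stereocentre is created: C2 and C3 are carried over from 11 with retention because the new bond is made at oxygen and at an sp2 carbon, so the syn (1R,2R) array becomes the 2,3-cis (2R,3R) flavan. The step needs ring closure rather than a five-membered or intermolecular alternative, which is secured by the benzyl group on O3 (only the C2 oxygen is free), by the local twofold symmetry of the difluoroaryl ring (either fluorine gives the same product) and by staging (cyclisation at room temperature before benzyl oxide and heat are applied); a benzyloxy-for-fluorine exchange that came first would still leave one ortho fluorine and converge on 13.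

Step 8
Reactants: 14 1-[4-(benzyloxy)-2-hydroxyphenyl]ethan-1-one; 15 4-(benzyloxy)benzaldehyde
Product: 17 rac-7-(benzyloxy)-2-[4-(benzyloxy)phenyl]chroman-4-one, via chalcone 16 (not isolated)
Conditions: pyrrolidine, EtOH, reflux
Reagents that add atoms: none
Why: Amine-mediated Claisen–Schmidt condensation should give the 2'-hydroxychalcone, which closes by intramolecular oxa-Michael addition to the racemic flavanone under the same conditions.

Step 9
Reactants: 17 rac-7-(benzyloxy)-2-[4-(benzyloxy)phenyl]chroman-4-one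
Product: 18 (2S,4S)-7-(benzyloxy)-2-[4-(benzyloxy)phenyl]chroman-4-ol
Conditions: RuCl[(S,S)-TsDPEN](p-cymene) (1 mol %), HCO2H/Et3N (5:2), EtOAc, rt, to about half conversion
Reagents that add atoms: none
Why: Noyori–Ikariya asymmetric transfer hydrogenation run as a kinetic resolution: the (S,S) catalyst sets (4S), and only the (2S) ketone can reach it through the favoured cis hydride delivery, so (2S,4S)-18 should form while (2R)-17 stays behind and is separated.

Step 10
Reactants: 13 (2R,3R)-3,5,7-tris(benzyloxy)-2-[3,4,5-tris(benzyloxy)phenyl]chromane; 18 (2S,4S)-7-(benzyloxy)-2-[4-(benzyloxy)phenyl]chroman-4-ol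
Product: 19 (2R,3R)-3,5,7-tris(benzyloxy)-8-{(2S,4R)-7-(benzyloxy)-2-[4-(benzyloxy)phenyl]chroman-4-yl}-2-[3,4,5-tris(benzyloxy)phenyl]chromane
Conditions: 13 (3 equiv, excess recovered), TMSOTf (0.1 equiv), 4 Å MS, CH2Cl2, −78 to −40 °C
Reagents that add atoms: none
Why: Friedel–Crafts alkylation: the acid ionises 18 to a flavan-4-yl cation stabilised by O1 and the 7-benzyloxy group, which should attack the phloroglucinol-type ring A of 13 at C8 (the less hindered site, preferred over C6 in 5,7-di-O-benzyl flavan-3-ols) by pseudo-axial approach to the half-chair cation with its C2 aryl pseudo-equatorial, setting (4R), that is 2,4-trans.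

Step 11
Reactants: 19 (2R,3R)-3,5,7-tris(benzyloxy)-8-{(2S,4R)-7-(benzyloxy)-2-[4-(benzyloxy)phenyl]chroman-4-yl}-2-[3,4,5-tris(benzyloxy)phenyl]chromane
Product: 20 (2R,3R)-8-[(2S,4R)-7-hydroxy-2-(4-hydroxyphenyl)chroman-4-yl]-2-(3,4,5-trihydroxyphenyl)chromane-3,5,7-triol
Conditions: H2 (1 atm), Pd(OH)2/C, degassed THF/MeOH/H2O, rt
Reagents that add atoms: none
Why: Hydrogenolysis of the eight benzyl ethers under neutral conditions should leave the interflavan C–C bond, both pyran rings and all four stereocentres untouched.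

Compound list
1 | 4-bromo-3,5-difluorophenol | Oc1cc(F)c(Br)c(F)c1 | starting material
2 | 5-(benzyloxy)-2-bromo-1,3-difluorobenzene | Fc1cc(OCc2ccccc2)cc(F)c1Br | intermediate
3 | methyl (2R)-oxirane-2-carboxylate | COC(=O)[C@H]1CO1 | starting material
4 | [4-(benzyloxy)-2,6-difluorophenyl]magnesium chloride | Cl[Mg]c1c(F)cc(OCc2ccccc2)cc1F | intermediate
5 | methyl (2R)-3-[4-(benzyloxy)-2,6-difluorophenyl]-2-hydroxypropanoate | COC(=O)[C@H](O)Cc1c(F)cc(OCc2ccccc2)cc1F | intermediate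
6 | methyl (2R)-2-(benzyloxy)-3-[4-(benzyloxy)-2,6-difluorophenyl]propanoate | COC(=O)[C@H](OCc1ccccc1)Cc1c(F)cc(OCc2ccccc2)cc1F | intermediate
7 | (2R)-2-(benzyloxy)-3-[4-(benzyloxy)-2,6-difluorophenyl]propanal | O=C[C@H](OCc1ccccc1)Cc1c(F)cc(OCc2ccccc2)cc1F | intermediate
8 | 5-bromobenzene-1,2,3-triol | Oc1cc(Br)cc(O)c1O | starting material
9 | 5-bromo-1,2,3-tris(benzyloxy)benzene | Brc1cc(OCc2ccccc2)c(OCc2ccccc2)c(OCc2ccccc2)c1 | intermediate
10 | [3,4,5-tris(benzyloxy)phenyl]magnesium bromide | Br[Mg]c1cc(OCc2ccccc2)c(OCc2ccccc2)c(OCc2ccccc2)c1 | intermediate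
11 | (1R,2R)-2-(benzyloxy)-3-[4-(benzyloxy)-2,6-difluorophenyl]-1-[3,4,5-tris(benzyloxy)phenyl]propan-1-ol | O[C@H](c1cc(OCc2ccccc2)c(OCc2ccccc2)c(OCc2ccccc2)c1)[C@H](OCc1ccccc1)Cc1c(F)cc(OCc2ccccc2)cc1F | intermediate
12 | (2R,3R)-3,7-bis(benzyloxy)-5-fluoro-2-[3,4,5-tris(benzyloxy)phenyl]chromane | C(c1ccccc1)Oc1cc(F)c2c(c1)O[C@H](c1cc(OCc3ccccc3)c(OCc3ccccc3)c(OCc3ccccc3)c1)[C@H](OCc1ccccc1)C2 | intermediate
13 | (2R,3R)-3,5,7-tris(benzyloxy)-2-[3,4,5-tris(benzyloxy)phenyl]chromane | C(c1ccccc1)Oc1cc(OCc2ccccc2)c2c(c1)O[C@H](c1cc(OCc3ccccc3)c(OCc3ccccc3)c(OCc3ccccc3)c1)[C@H](OCc1ccccc1)C2 | intermediate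
14 | 1-[4-(benzyloxy)-2-hydroxyphenyl]ethan-1-one | CC(=O)c1ccc(OCc2ccccc2)cc1O | starting material
15 | 4-(benzyloxy)benzaldehyde | O=Cc1ccc(OCc2ccccc2)cc1 | starting material
16 | (E)-1-[4-(benzyloxy)-2-hydroxyphenyl]-3-[4-(benzyloxy)phenyl]prop-2-en-1-one | O=C(/C=C/c1ccc(OCc2ccccc2)cc1)c1ccc(OCc2ccccc2)cc1O | intermediate
17 | rac-7-(benzyloxy)-2-[4-(benzyloxy)phenyl]chroman-4-one | O=C1CC(c2ccc(OCc3ccccc3)cc2)Oc2cc(OCc3ccccc3)ccc21 | intermediate
18 | (2S,4S)-7-(benzyloxy)-2-[4-(benzyloxy)phenyl]chroman-4-ol | C(c1ccccc1)Oc1ccc([C@@H]2C[C@H](O)c3ccc(OCc4ccccc4)cc3O2)cc1 | intermediate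
19 | (2R,3R)-3,5,7-tris(benzyloxy)-8-{(2S,4R)-7-(benzyloxy)-2-[4-(benzyloxy)phenyl]chroman-4-yl}-2-[3,4,5-tris(benzyloxy)phenyl]chromane | C(c1ccccc1)Oc1ccc([C@@H]2C[C@@H](c3c(OCc5ccccc5)cc(OCc5ccccc5)c4c3O[C@H](c3cc(OCc5ccccc5)c(OCc5ccccc5)c(OCc5ccccc5)c3)[C@H](OCc3ccccc3)C4)c3ccc(OCc4ccccc4)cc3O2)cc1 | intermediate
20 | (2R,3R)-8-[(2S,4R)-7-hydroxy-2-(4-hydroxyphenyl)chroman-4-yl]-2-(3,4,5-trihydroxyphenyl)chromane-3,5,7-triol | Oc1ccc([C@@H]2C[C@@H](c3c(O)cc(O)c4c3O[C@H](c3cc(O)c(O)c(O)c3)[C@H](O)C4)c3ccc(O)cc3O2)cc1 | target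

Total step count: 11. Longest linear sequence: 8 steps (1, 2, 3, 4, 6, 7, 10, 11).

Steps most likely to fail

Step 7. The intermolecular displacement of the C5 fluoride may stall on the electron-rich fluoroflavan, or benzyl oxide may consume both fluorides before ring closure. The fallback moves the intermolecular substitution to the symmetric stage, where the fluorides are activated by the ortho bromine; it sets out from 2 and comes back at 13. BnOK (1 equiv, NMP, rt to 60 °C) should convert 2 into 1,5-bis(benzyloxy)-2-bromo-3-fluorobenzene F1 as a single regioisomer, since the two fluorines are equivalent. Exchange with i-PrMgCl·LiCl and CuI-catalysed opening of 3 gives methyl (2R)-3-[2,4-bis(benzyloxy)-6-fluorophenyl]-2-hydroxypropanoate F2. Benzylation as in step 3 gives methyl (2R)-2-(benzyloxy)-3-[2,4-bis(benzyloxy)-6-fluorophenyl]propanoate F3, and i-Bu2AlH gives (2R)-2-(benzyloxy)-3-[2,4-bis(benzyloxy)-6-fluorophenyl]propanal F4. Chelation-controlled addition of 10 gives (1R,2R)-2-(benzyloxy)-3-[2,4-bis(benzyloxy)-6-fluorophenyl]-1-[3,4,5-tris(benzyloxy)phenyl]propan-1-ol F5. KH in NMP then closes ring C by a single intramolecular substitution of the one remaining fluoride to give 13.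

Step 10. Facial selectivity at the flavan-4-yl cation may be poor, attack may occur at C6, 13 may be alkylated twice, or 18 may self-condense. The fallback builds the upper heterocycle on C8 under reagent control; it sets out from 13 and comes back at 19. NBS (CH2Cl2, −20 °C) should brominate 13 at C8 to (2R,3R)-3,5,7-tris(benzyloxy)-8-bromo-2-[3,4,5-tris(benzyloxy)phenyl]chromane F6. Exchange with n-BuLi (THF, −78 °C) and a DMF quench gives (2R,3R)-3,5,7-tris(benzyloxy)-2-[3,4,5-tris(benzyloxy)phenyl]chromane-8-carbaldehyde F7. Claisen–Schmidt condensation with 1-[4-(benzyloxy)phenyl]ethan-1-one (KOH, EtOH/THF) gives (E)-1-[4-(benzyloxy)phenyl]-3-{(2R,3R)-3,5,7-tris(benzyloxy)-2-[3,4,5-tris(benzyloxy)phenyl]chroman-8-yl}prop-2-en-1-one F8. Hayashi–Miyaura addition of [4-(benzyloxy)-2-hydroxyphenyl]boronic acid, with Rh(acac)(C2H4)2 and the BINAP antipode that delivers the (R) diarylmethine, gives (3R)-3-[4-(benzyloxy)-2-hydroxyphenyl]-1-[4-(benzyloxy)phenyl]-3-{(2R,3R)-3,5,7-tris(benzyloxy)-2-[3,4,5-tris(benzyloxy)phenyl]chroman-8-yl}propan-1-one F9. Transfer hydrogenation with RuCl[(R,R)-TsDPEN](p-cymene) and HCO2H/Et3N gives (1R,3R)-3-[4-(benzyloxy)-2-hydroxyphenyl]-1-[4-(benzyloxy)phenyl]-3-{(2R,3R)-3,5,7-tris(benzyloxy)-2-[3,4,5-tris(benzyloxy)phenyl]chroman-8-yl}propan-1-ol F10. Mitsunobu ring closure (PPh3, DIAD, THF, 0 °C) with inversion at the carbinol then gives 19 with the (2S,4R) upper unit.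

Step 6. Chelation control may erode, or the α-alkoxy aldehyde may epimerise before addition. The fallback avoids the aldehyde and sets the carbinol by reduction; it sets out from 6 and comes back at 11. MeNH(OMe)·HCl with i-PrMgCl (THF, −20 °C) should convert 6 into (2R)-2-(benzyloxy)-3-[4-(benzyloxy)-2,6-difluorophenyl]-N-methoxy-N-methylpropanamide F11. Addition of 10 gives (2R)-2-(benzyloxy)-3-[4-(benzyloxy)-2,6-difluorophenyl]-1-[3,4,5-tris(benzyloxy)phenyl]propan-1-one F12. Felkin–Anh-controlled reduction with LiBH(s-Bu)3 (THF, −78 °C) should then give the syn alcohol 11.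

Further compounds
F1 | step 7 | 1,5-bis(benzyloxy)-2-bromo-3-fluorobenzene | Fc1cc(OCc2ccccc2)cc(OCc2ccccc2)c1Br
F2 | step 7 | methyl (2R)-3-[2,4-bis(benzyloxy)-6-fluorophenyl]-2-hydroxypropanoate | COC(=O)[C@H](O)Cc1c(F)cc(OCc2ccccc2)cc1OCc1ccccc1
F3 | step 7 | methyl (2R)-2-(benzyloxy)-3-[2,4-bis(benzyloxy)-6-fluorophenyl]propanoate | COC(=O)[C@H](OCc1ccccc1)Cc1c(F)cc(OCc2ccccc2)cc1OCc1ccccc1
F4 | step 7 | (2R)-2-(benzyloxy)-3-[2,4-bis(benzyloxy)-6-fluorophenyl]propanal | O=C[C@H](OCc1ccccc1)Cc1c(F)cc(OCc2ccccc2)cc1OCc1ccccc1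
F5 | step 7 | (1R,2R)-2-(benzyloxy)-3-[2,4-bis(benzyloxy)-6-fluorophenyl]-1-[3,4,5-tris(benzyloxy)phenyl]propan-1-ol | O[C@H](c1cc(OCc2ccccc2)c(OCc2ccccc2)c(OCc2ccccc2)c1)[C@H](OCc1ccccc1)Cc1c(F)cc(OCc2ccccc2)cc1OCc1ccccc1
F6 | step 10 | (2R,3R)-3,5,7-tris(benzyloxy)-8-bromo-2-[3,4,5-tris(benzyloxy)phenyl]chromane | C(c1ccccc1)Oc1cc(OCc2ccccc2)c2c(c1Br)O[C@H](c1cc(OCc3ccccc3)c(OCc3ccccc3)c(OCc3ccccc3)c1)[C@H](OCc1ccccc1)C2
F7 | step 10 | (2R,3R)-3,5,7-tris(benzyloxy)-2-[3,4,5-tris(benzyloxy)phenyl]chromane-8-carbaldehyde | C(c1ccccc1)Oc1cc(OCc2ccccc2)c2c(c1C=O)O[C@H](c1cc(OCc3ccccc3)c(OCc3ccccc3)c(OCc3ccccc3)c1)[C@H](OCc1ccccc1)C2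
F8 | step 10 | (E)-1-[4-(benzyloxy)phenyl]-3-{(2R,3R)-3,5,7-tris(benzyloxy)-2-[3,4,5-tris(benzyloxy)phenyl]chroman-8-yl}prop-2-en-1-one | C(c1ccccc1)Oc1cc(OCc2ccccc2)c2c(c1/C=C/C(=O)c1ccc(OCc3ccccc3)cc1)O[C@H](c1cc(OCc3ccccc3)c(OCc3ccccc3)c(OCc3ccccc3)c1)[C@H](OCc1ccccc1)C2
F9 | step 10 | (3R)-3-[4-(benzyloxy)-2-hydroxyphenyl]-1-[4-(benzyloxy)phenyl]-3-{(2R,3R)-3,5,7-tris(benzyloxy)-2-[3,4,5-tris(benzyloxy)phenyl]chroman-8-yl}propan-1-one | O=C(c1ccc(OCc2ccccc2)cc1)C[C@@H](c1c(OCc2ccccc2)cc(OCc2ccccc2)c2c1O[C@H](c1cc(OCc3ccccc3)c(OCc3ccccc3)c(OCc3ccccc3)c1)[C@H](OCc1ccccc1)C2)c1ccc(OCc2ccccc2)cc1O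
F10 | step 10 | (1R,3R)-3-[4-(benzyloxy)-2-hydroxyphenyl]-1-[4-(benzyloxy)phenyl]-3-{(2R,3R)-3,5,7-tris(benzyloxy)-2-[3,4,5-tris(benzyloxy)phenyl]chroman-8-yl}propan-1-ol | O[C@@H](c1ccc(OCc2ccccc2)cc1)C[C@@H](c1c(OCc2ccccc2)cc(OCc2ccccc2)c2c1O[C@H](c1cc(OCc3ccccc3)c(OCc3ccccc3)c(OCc3ccccc3)c1)[C@H](OCc1ccccc1)C2)c1ccc(OCc2ccccc2)cc1O
F11 | step 6 | (2R)-2-(benzyloxy)-3-[4-(benzyloxy)-2,6-difluorophenyl]-N-methoxy-N-methylpropanamide | CON(C)C(=O)[C@H](OCc1ccccc1)Cc1c(F)cc(OCc2ccccc2)cc1F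
F12 | step 6 | (2R)-2-(benzyloxy)-3-[4-(benzyloxy)-2,6-difluorophenyl]-1-[3,4,5-tris(benzyloxy)phenyl]propan-1-one | O=C(c1cc(OCc2ccccc2)c(OCc2ccccc2)c(OCc2ccccc2)c1)[C@H](OCc1ccccc1)Cc1c(F)cc(OCc2ccccc2)cc1F
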